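Readings and results were computed for an exercise, noise included.

At the reading time of 8.0 h, the two earlier flasks seemed to disagree: birch, charged with 6.8 mM of solid electrophile, showed product at 8.5 % of its charge, and elm, charged with 29 mM, showed 2.5 %. Three new flasks are to be read at that same time.

| flask | solid electrophile | nucleophile | free base | remark | time |
|---|---|---|---|---|---|
| birch | 6.8 mM | 21 mM | 22 mM | run made earlier |  |
| elm | 29 mM | 21 mM | 22 mM | run made earlier |  |
| west | 5.0 mM | 21.0 mM | 22.0 mM |  | 8.0 h |
| east | 10 mM | 21.0 mM | 22.0 mM |  | 8.0 h |
| south | 20 mM | 21.0 mM | 22.0 mM |  | 8.0 h |

- birch (time / h: product / %): 0.417: 0; 1.33: 0.4; 2.50: 1.4; 3.00: 1.1; 5.00: 3.1; 6.00: 4.6; 8.00: 8.5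
- elm (time / h: product / %): 0.417: 0; 1.33: 0.2; 2.50: 0.1; 3.00: 0; 5.00: 0.9; 6.00: 0; 8.00: 2.5

(standard deviation of a reading: 0.5 percentage points)

- the earlier runs were read with a standard deviation of 0.5 percentage points
- at the start none of the solid electrophile is in solution
- "hardly changes" means that all values lie within two and a half points (for a concentration: within two and a half percent of the largest)

* [product] at the end for west, east, south, in this order
* how that number moves from the first to the last of them (falls all the way / rises all the way / falls, then rises / rises, then falls / hardly changes)

A falling fraction need not mean a poorer flask, so I multiplied each fraction by its charge. Birch gave 0.578 mM, and this is the quantity I carried, the made amount: fraction read times charge, at the reading time. Elm, a separate flask, gave the second route, 0.725 mM. The two routes came close, though not level, so I tested each on the other flask, in fractions.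

Birch's amount predicted 1.99 % for elm, which lies 0.51 percentage points from the reading, about the scatter of 0.5 points. Elm's amount predicted 10.7 % for birch, which lies 2.2 points from the reading. Elm's route was the looser one, because a point of fraction is worth more in elm than in birch.

I therefore kept birch's amount. The two runs read as apparent zero order in the charged solid, so I reckoned the same amount for each new flask: 11.6 % of the charge for west, 5.78 % for east and 2.89 % for south. West was the risky one, since its charge lies below both charges tried so far, and the readings, which were of product, could not show how much of its solid would remain.

The forecast was 0.56 mM, 0.56 mM and 0.56 mM, shape "hardly changes", a little below my amount. Its ground was this: “a fourfold change in solid charge leaves the absolute product unchanged”.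

The flasks gave 0.554 mM, 0.554 mM and 0.554 mM, shape "hardly changes".

    electrophile + nucleophile → acid set free + product (k = 3.61 M⁻¹ h⁻¹)
    nucleophile + acid set free ⇌ protonated nucleophile, settled at all times (K = 2.05 × 10⁵ M⁻¹)
    acid set free + free base ⇌ salt of the base, settled at all times (K = 8000 M⁻¹)
    acid set free → by-product carried off (k = 0.0441 h⁻¹)
    solid electrophile ⇌ electrophile, rate k5*(cs5 - [electrophile]) while solid is left; crystals form when [electrophile] > cs5 (solubility = 14.0 mM, k = 0.0246 h⁻¹)
    nucleophile ⇌ dormant form (K = 1.84, k = 0.0317 h⁻¹)

At 8.00 h, west, the smallest charge of the new flasks, still held 49.2 % of its charge as solid electrophile. The made amount, divided by the charge, gave south 2.89 % against the 2.77 % it reached, and it gave west 11.6 % against 11.1 %.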